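**Retrosynthetic overview**
- The C8 prenyl group comes last, by aromatic Claisen rearrangement of a 7-O-(1,1-dimethylallyl) ether; that ether comes from the 7-O-(1,1-dimethylpropargyl) ether by semi-hydrogenation.
- The 7-O-propargyl ether comes from chemoselective O-alkylation of the 5,7,3'-trihydroxy pyranoflavone core.
- Key step: phloroglucinol is fused with a ring B β-ketoester that carries an aryl 1,1-dimethylpropargyl ether. Aroylketene annulation closes ring C and propargyl Claisen/electrocyclisation closes ring D in the same operation.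
- The β-ketoester comes from 3',4'-dihydroxyacetophenone by 4-O-propargylation and C-ethoxycarbonylation.
- Ring order: rings A and B are bought, rings C and D form together, and the prenyl group is added last. One tertiary propargyl chloride supplies both ring D and the prenyl group.

Assumption: the target has no stereocentre and no stereogenic double bond, so it is achiral and no stereocontrol is needed.

**Step 1**
Reactants: 1 1-(3,4-dihydroxyphenyl)ethan-1-one (3',4'-dihydroxyacetophenone); 2 3-chloro-3-methylbut-1-yne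
Product: 3 1-[3-hydroxy-4-(2-methylbut-3-yn-2-yloxy)phenyl]ethan-1-one
Conditions: 2 (1.2 equiv), DBU (1.05 equiv), CuCl2 (1 mol%), MeCN, 0 °C → rt
Reagents that add atoms: 3-chloro-3-methylbut-1-yne (2), CC(C)(Cl)C#C
Why: Copper-catalysed propargylic O-alkylation (Williamson-type etherification): one equivalent of DBU ionises only the more acidic 4-OH (para to the acetyl group), and this phenoxide captures the copper-activated tertiary propargylic chloride, leaving the 3-OH free; no stereocentre is formed.

**Step 2**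
Reactants: 3 1-[3-hydroxy-4-(2-methylbut-3-yn-2-yloxy)phenyl]ethan-1-one; 4 diethyl carbonate
Product: 5 ethyl 3-[3-hydroxy-4-(2-methylbut-3-yn-2-yloxy)phenyl]-3-oxopropanoate
Conditions: NaH (3.5 equiv), 4 (5 equiv), THF, reflux; AcOH quench, 0 °C
Reagents that add atoms: diethyl carbonate (4), CCOC(=O)OCC
Why: Crossed Claisen condensation (C-ethoxycarbonylation of the methyl ketone enolate), driven by formation of the stabilised β-ketoester enolate; the sodium phenoxide is inert because any aryl carbonate is cleaved back by ethoxide, and the tertiary propargyl ether has no propargylic hydrogen to isomerise.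

**Step 3**
Reactants: 5 ethyl 3-[3-hydroxy-4-(2-methylbut-3-yn-2-yloxy)phenyl]-3-oxopropanoate; 6 benzene-1,3,5-triol (phloroglucinol)
Product: 10 5,7-dihydroxy-2-(8-hydroxy-2,2-dimethyl-2H-chromen-6-yl)-4H-chromen-4-one, via aroylketene 7 (not isolated), via triketone 8 (not isolated), via flavone propargyl ether 9 (not isolated)
Conditions: 6 (1.5 equiv, anhydrous), neat melt, N2, 170 → 240 °C (microwave or metal bath), 15 min, EtOH/H2O distilled off
Reagents that add atoms: benzene-1,3,5-triol (6), Oc1cc(O)cc(O)c1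
Why: Proposed new method: a thermal domino in which 5 loses EtOH to give aroylketene 7, which C-acylates phloroglucinol to triketone 8 and cyclodehydrates to flavone 9 (closest known type: Mentzer-type neat fusion of phloroglucinol with ethyl aroylacetates to 5,7-dihydroxyflavones), while in the same melt the aryl 1,1-dimethylpropargyl ether undergoes aromatic Claisen rearrangement to its only free ortho carbon, [1,5]-H shift and oxa-6π electrocyclisation to the 2,2-dimethyl-2H-chromene (closest known type: thermal chromene synthesis from aryl propargyl ethers), so rings C and D close in one operation; phloroglucinol is symmetric, so there is no regiochemical choice, and no stereocentre is formed.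

**Step 4**
Reactants: 10 5,7-dihydroxy-2-(8-hydroxy-2,2-dimethyl-2H-chromen-6-yl)-4H-chromen-4-one; 2 3-chloro-3-methylbut-1-yne
Product: 11 5-hydroxy-2-(8-hydroxy-2,2-dimethyl-2H-chromen-6-yl)-7-(2-methylbut-3-yn-2-yloxy)-4H-chromen-4-one
Conditions: 2 (1.3 equiv), DBU (1.05 equiv), CuCl2 (5 mol%), MeCN/DMF (4:1), 0 °C → rt
Reagents that add atoms: 3-chloro-3-methylbut-1-yne (2), CC(C)(Cl)C#C
Why: Chemoselective copper-catalysed propargylic etherification (Williamson type): one equivalent of DBU ionises only the vinylogous-acid 7-OH, since the 5-OH is held in a hydrogen bond to the 4-carbonyl and the guaiacol-like 3'-OH is far less acidic.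

**Step 5**
Reactants: 11 5-hydroxy-2-(8-hydroxy-2,2-dimethyl-2H-chromen-6-yl)-7-(2-methylbut-3-yn-2-yloxy)-4H-chromen-4-one
Product: 13 5,7-dihydroxy-2-(8-hydroxy-2,2-dimethyl-2H-chromen-6-yl)-8-(3-methylbut-2-en-1-yl)-4H-chromen-4-one, via reverse-prenyl ether 12 (not isolated)
Conditions: H2 (1 atm, stopped at 1.0 equiv uptake), Pd/CaCO3 poisoned with Pb(OAc)2 (Lindlar catalyst), quinoline, PhMe/EtOAc (4:1), rt; filter (Celite); filtrate 120 °C, sealed tube, 3 h
Reagents that add atoms: none
Why: Lindlar semi-hydrogenation of the terminal alkyne (the chromene and flavone C=C bonds are inert to the poisoned catalyst) gives the aryl 1,1-dimethylallyl ether 12, whose aromatic Claisen rearrangement ([3,3] with allyl inversion) puts a linear prenyl group on an ortho carbon, C8 being favoured over C6 because the chelated 5-OH/4-carbonyl fixes the higher double-bond character in the C7–C8 bond (the same bias that gives angular products from chelated 1-hydroxy-3-allyloxy xanthones and acridones); no stereocentre is formed.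

**Compound list**
1 | 1-(3,4-dihydroxyphenyl)ethan-1-one | CC(=O)c1ccc(O)c(O)c1 | starting material
2 | 3-chloro-3-methylbut-1-yne | CC(C)(Cl)C#C | starting material
3 | 1-[3-hydroxy-4-(2-methylbut-3-yn-2-yloxy)phenyl]ethan-1-one | CC(=O)c1ccc(OC(C)(C)C#C)c(O)c1 | intermediate
4 | diethyl carbonate | CCOC(=O)OCC | starting material
5 | ethyl 3-[3-hydroxy-4-(2-methylbut-3-yn-2-yloxy)phenyl]-3-oxopropanoate | CCOC(=O)CC(=O)c1ccc(OC(C)(C)C#C)c(O)c1 | intermediate
6 | benzene-1,3,5-triol (phloroglucinol) | Oc1cc(O)cc(O)c1 | starting material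
7 | 3-[3-hydroxy-4-(2-methylbut-3-yn-2-yloxy)phenyl]-3-oxoprop-1-en-1-one (aroylketene) | O=C=CC(=O)c1ccc(OC(C)(C)C#C)c(O)c1 | intermediate
8 | 1-[3-hydroxy-4-(2-methylbut-3-yn-2-yloxy)phenyl]-3-(2,4,6-trihydroxyphenyl)propane-1,3-dione | O=C(CC(=O)c1c(O)cc(O)cc1O)c1ccc(OC(C)(C)C#C)c(O)c1 | intermediate
9 | 5,7-dihydroxy-2-[3-hydroxy-4-(2-methylbut-3-yn-2-yloxy)phenyl]-4H-chromen-4-one | O=c1cc(-c2ccc(OC(C)(C)C#C)c(O)c2)oc2cc(O)cc(O)c12 | intermediate
10 | 5,7-dihydroxy-2-(8-hydroxy-2,2-dimethyl-2H-chromen-6-yl)-4H-chromen-4-one | O=c1cc(-c2cc(O)c3c(c2)C=CC(C)(C)O3)oc2cc(O)cc(O)c12 | intermediate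
11 | 5-hydroxy-2-(8-hydroxy-2,2-dimethyl-2H-chromen-6-yl)-7-(2-methylbut-3-yn-2-yloxy)-4H-chromen-4-one | O=c1cc(-c2cc(O)c3c(c2)C=CC(C)(C)O3)oc2cc(OC(C)(C)C#C)cc(O)c12 | intermediate
12 | 5-hydroxy-2-(8-hydroxy-2,2-dimethyl-2H-chromen-6-yl)-7-(2-methylbut-3-en-2-yloxy)-4H-chromen-4-one | O=c1cc(-c2cc(O)c3c(c2)C=CC(C)(C)O3)oc2cc(OC(C)(C)C=C)cc(O)c12 | intermediate
13 | 5,7-dihydroxy-2-(8-hydroxy-2,2-dimethyl-2H-chromen-6-yl)-8-(3-methylbut-2-en-1-yl)-4H-chromen-4-one | CC(C)=CCc1c(O)cc(O)c2c(=O)cc(-c3cc(O)c4c(c3)C=CC(C)(C)O4)oc12 | target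

**Step count and risks**
Total step count: 5. Step 5 is one telescoped operation, with a filtration between the hydrogenation and the thermolysis. Longest linear sequence: 5 steps (1 → 3 → 5 → 10 → 11 → 13).

The three steps most likely to fail, in falling order of risk, are step 3, step 5 and step 4.

Step 3 may fail because the free phenol, the alkyne and the chromene all have to survive a 240 °C acylketene melt. The fallback sets out from 3 and comes back at 10, and it uncouples the two ring closures. Compound 3 is heated in N,N-diethylaniline at 190 °C so that ring D closes first, giving 1-(8-hydroxy-2,2-dimethyl-2H-chromen-6-yl)ethan-1-one F1. NaH and diethyl carbonate 4 in THF then give ethyl 3-(8-hydroxy-2,2-dimethyl-2H-chromen-6-yl)-3-oxopropanoate F2. Fusion of F2 with 6 then only has to close ring C and gives 10.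

Step 4 may fail because alkylation with a tertiary chloride is sluggish and some 3'-O-alkylation is possible. The fallback sets out from 10 and comes back at 12, and it puts the 1,1-dimethylallyl group on oxygen directly by palladium π-allyl chemistry instead of alkylation and reduction. tert-Butyl 2-methylbut-3-en-2-yl carbonate F3 is made from 2-methylbut-3-en-2-ol, n-BuLi and Boc2O. With Pd(PPh3)4 (2 mol%) in THF at 0 °C it ionises and loses CO2, and the tert-butoxide released deprotonates only the most acidic phenol (7-OH). That phenoxide attacks the more substituted allyl terminus to give 12. The palladium is removed through a silica pad and 12 is heated as in the second half of step 5.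

Step 5 may fail through over-reduction of the alkyne or through a poor C8 to C6 ratio in the Claisen step. The fallback sets out from 10 and comes back at 13, replacing steps 4 and 5. It reaches C8 by a para-Claisen (Claisen–Cope) sequence from O5 instead of an ortho-Claisen from O7.
- Ac2O (2.2 equiv) in pyridine at 0 °C acetylates the 7-OH and 3'-OH but not the chelated 5-OH, giving 2-(8-acetoxy-2,2-dimethyl-2H-chromen-6-yl)-5-hydroxy-4-oxo-4H-chromen-7-yl acetate F4.
- Mitsunobu etherification with 3-methylbut-2-en-1-ol, PPh3 and DIAD in THF gives 2-(8-acetoxy-2,2-dimethyl-2H-chromen-6-yl)-5-[(3-methylbut-2-en-1-yl)oxy]-4-oxo-4H-chromen-7-yl acetate F5.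
- Tris(6,6,7,7,8,8,8-heptafluoro-2,2-dimethyloctane-3,5-dionato)europium, Eu(C10H10F7O2)3 (10 mol%), in ClCH2CH2Cl at 60–80 °C drives the [3,3] shift to C6 and the Cope shift on to C8, giving 2-(8-acetoxy-2,2-dimethyl-2H-chromen-6-yl)-5-hydroxy-8-(3-methylbut-2-en-1-yl)-4-oxo-4H-chromen-7-yl acetate F6.
- K2CO3 in MeOH at rt removes both acetates and gives 13.

**Further compounds**
F1 | step 3 | 1-(8-hydroxy-2,2-dimethyl-2H-chromen-6-yl)ethan-1-one | CC(=O)c1cc(O)c2c(c1)C=CC(C)(C)O2
F2 | step 3 | ethyl 3-(8-hydroxy-2,2-dimethyl-2H-chromen-6-yl)-3-oxopropanoate | CCOC(=O)CC(=O)c1cc(O)c2c(c1)C=CC(C)(C)O2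
F3 | step 4 | tert-butyl 2-methylbut-3-en-2-yl carbonate | C=CC(C)(C)OC(=O)OC(C)(C)C
F4 | step 5 | 2-(8-acetoxy-2,2-dimethyl-2H-chromen-6-yl)-5-hydroxy-4-oxo-4H-chromen-7-yl acetate | CC(=O)Oc1cc(O)c2c(=O)cc(-c3cc(OC(C)=O)c4c(c3)C=CC(C)(C)O4)oc2c1
F5 | step 5 | 2-(8-acetoxy-2,2-dimethyl-2H-chromen-6-yl)-5-[(3-methylbut-2-en-1-yl)oxy]-4-oxo-4H-chromen-7-yl acetate | CC(=O)Oc1cc(OCC=C(C)C)c2c(=O)cc(-c3cc(OC(C)=O)c4c(c3)C=CC(C)(C)O4)oc2c1
F6 | step 5 | 2-(8-acetoxy-2,2-dimethyl-2H-chromen-6-yl)-5-hydroxy-8-(3-methylbut-2-en-1-yl)-4-oxo-4H-chromen-7-yl acetate | CC(=O)Oc1cc(O)c2c(=O)cc(-c3cc(OC(C)=O)c4c(c3)C=CC(C)(C)O4)oc2c1CC=C(C)C
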